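**Numbering used throughout.** Ring A: C1' (OH), C2' (ether O), C3' (H), C4' (Br), C5' (H), C6' (H). Ring B: C1 (ether O), C2 (OH), C3 (Br), C4 (H), C5 (Br), C6 (Br). Compound numbers 1–17 are fixed by the steps below; 17 is the target.

## Analysis of the target

The target 17 is a diaryl ether of two benzene rings and has no stereocentre, so the whole problem is one of substitution pattern. Ring A is a 1,2-dioxygenated benzene with the free hydroxyl at C1', the ether oxygen at C2' and one bromine at C4', para to the hydroxyl. Ring B carries a substituent on five of its six carbons: the ether oxygen at C1, a hydroxyl at C2, bromine at C3, C5 and C6, and hydrogen only at C4. The sensitive groups are the four aryl bromides, which exclude organolithium reagents, zerovalent palladium and hydrogenolysis, and the two phenols, which oxidise easily once free. The first difficulty is that the ether oxygen on ring B sits between the hydroxyl carbon C2 and the bromine-bearing carbon C6, so a direct aryl–oxygen coupling there would be doubly ortho-hindered and would have to choose among several carbon–halogen bonds. The second is that the C6 bromine is meta to the ring B hydroxyl and cannot be placed by brominating a 2-aryloxyphenol, while C4, para to the ether oxygen, must stay free. The strategy rests on ring A, which has oxygen on the adjacent carbons C1' and C2' and no carbon substituent. C1', C6', C5' and C4' can therefore come from C3 to C6 of a 3-acyloxy-2-pyrone, and C2' and C3' from the two carbons of an alkynyl ether whose oxygen already carries the finished ring B.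

## Retrosynthetic reasoning

The last bond cut is the O–methyl bond at C2 of ring B, which leads from 17 back to 15. The methyl group is what distinguishes the two ring B oxygens from the first step on. It survives base, heat and electrophilic bromine, and a boron trihalide removes it at the end without touching the aryl bromides or the diaryl ether.

The C4'–Br bond is cut next, giving 14. C4' is para to the ring A hydroxyl, the position that hydroxyl activates most, and ring B has no reactive position left by then. Placing this bromine late spares the pyrone a substituent at C6. The hydroxyl of 14 is traced to the acetate 13, the form in which it leaves the ring-forming step.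

Ring A of 13 is then taken apart at C1'–C2' and C3'–C4', giving the alkynyl ether 9 and the pyrone 11. In the forward sense the two react by [4+2] cycloaddition to the bridged lactone 12, which loses its one-carbon lactone bridge to become the benzene ring. The cut is made here because it removes every aryl–oxygen bond formation from the route: the crowded C1–O bond of ring B is already present in 9 as a bond from oxygen to an sp carbon. The forward reaction must place the oxygen-bearing alkyne carbon next to the acetoxy-bearing carbon C3 of 11, so that the two oxygens end up ortho.

The pyrone 11 is the O-acetyl derivative of the purchasable hydroxypyrone 10. The acetyl group removes the acidic proton and lowers the electron density of the diene.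

The triple bond of 9 comes from loss of HCl from the (Z)-chlorovinyl ether 8. The O–C(sp2) bond of 8 comes from addition of the phenoxide of 5 to the haloalkyne 7, generated in the flask from the dichloroalkene 6. Organolithium routes to alkynyl ethers are excluded by the three aryl bromides of ring B, so the route uses elimination with an alkoxide.

The phenol 5 is traced through its acetate 4 to 2 and the purchasable bromoguaiacol 1. The two bonds cut are C3–Br and C5–Br of ring B. Compound 1 already holds the C6 bromine, ortho to the future ether oxygen, which no directing effect could install later. With the hydroxyl masked as acetate, the methoxy group is the only strong donor and directs to its ortho and para positions, which are C3 and C5. C4, para to the acetoxy group, stays free.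

## Alternatives that were turned down

Alternative 1: Ring B is built from a non-aromatic six-membered 1,3-dione. The ether carbon C1 is the central carbon of the dione and the two carbonyl carbons become C2 (hydroxyl) and C6 (bromine). In the forward key step the keto ester A1, methyl 6-(5-bromo-2-methoxyphenoxy)-5-oxohexanoate, is cyclised with an alkoxide base. The enolate on the aryloxy-bearing carbon attacks the ester in a Claisen condensation (6-exo-trig) and gives the dione A2.
- For it: the aryl–O–carbon bond comes from simple alkylation of an unhindered ring A phenol, the cyclisation is textbook chemistry driven by the stabilised dione enolate, and the 1,3-dicarbonyl maps exactly onto the O/Br pair flanking C1.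
- Against it: A2 lies two oxidation levels below a phenol. One carbonyl must become a vinyl bromide, the ring must be dehydrogenated without losing that bromide, two more bromines must go onto ring B beside an anisole-type ring A, and the methyl ether must be cleaved. That is five or more operations after the key step, and the aromatisation has no mild standard solution.
- Comparison: the ether bond formation is more reliable than the cycloaddition chosen here. The chosen route offers instead an aromatic ring straight from the key step, no oxidation-level adjustment, and bromines placed on precursors whose directing effects are unambiguous.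

Alternative 2: Both the C1–O and the C6–Br bond of ring B are cut, leading back to an aryne. In the forward key step the borylaryne A3 is generated from an ortho-iodoaryl triflate with i-PrMgCl·LiCl. The magnesium phenoxide of ring A adds to the aryne carbon next to boron, and the arylmagnesium formed on the neighbouring carbon is quenched with an electrophilic bromine donor to give the boronate A4. Oxidation of C–B to C–OH, dibromination ortho and para to that hydroxyl, and demethylation would finish the synthesis.
- For it: one flask sets the C1–O and C6–Br bonds, boron becomes the C2 hydroxyl that then directs the last two bromines, and only about three steps follow the key step. On paper it is the shortest route.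
- Against it: magnesium phenoxides are poor oxygen nucleophiles towards arynes and can react through carbon. The Grignard reagent that generates the aryne competes as a nucleophile, the ring A bromide is exposed to halogen–magnesium exchange, and the aryne precursor with iodine, triflate and boron on three adjacent carbons itself needs several steps.
- Comparison: it is stronger on step count after the key step and on directness for ring B. The chosen route offers instead a key step between two neutral closed-shell partners under base-free thermal conditions, with no organometallic near an aryl bromide.

Alternative 3: Ring A is cut at C2'–C3' and C5'–C6', so that three carbons come from a ketone and three from a vinamidinium salt. In the forward key step the aryloxyacetone A5 and the 2-bromovinamidinium salt A6 are condensed with an alkoxide base. Condensation at the aryloxymethylene carbon is followed by ring closure through the methyl group, with loss of two molecules of dimethylamine, giving the phenol A7. A7 is identical with 15.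
- For it: A5 is one alkylation from the phenol 5, ring A arrives with its bromine already at C4', and A7 is one demethylation from the target. It is about three steps shorter than the chosen route and involves no thermally fragile alkyne.
- Against it: such benzannulations are dependable with doubly activated ketones, but here the second C–C bond must form through an unactivated methyl group. After the first condensation the aryloxy group sits on an electrophilic sp2 carbon, where addition–elimination by amine or alkoxide can expel the stabilised phenoxide of 5. Hot alkoxide also meets a tribromoarene.
- Comparison: it is stronger on step economy and on placing the ring A bromine. The chosen route offers instead a pericyclic, base-free ring formation in which the aryl–oxygen bond is a spectator, so its uncertainty is reactivity, not a competing fragmentation. Because both routes share phenol 5, this alternative is the natural second choice.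

Key step: step 7

Assumption: 3-hydroxy-2H-pyran-2-one (10) is taken as a purchasable catalogue compound.

## Steps

Step 1
Reactants: 1 2-bromo-6-methoxyphenol
Product: 2 2-bromo-6-methoxyphenyl acetate
Conditions: Ac2O, pyridine, DMAP (cat.), CH2Cl2, 0 °C to rt
Reagents that add atoms: acetic anhydride CC(=O)OC(C)=O
Why: O-acetylation of a phenol (nucleophilic acyl substitution); masking the hydroxyl switches off its para-directing power so that the methoxy group alone steers step 2.

Step 2
Reactants: 2 2-bromo-6-methoxyphenyl acetate
Product: 4 2,3,5-tribromo-6-methoxyphenyl acetate, via 2,3-dibromo-6-methoxyphenyl acetate 3 (not isolated)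
Conditions: Br2 (2.5 equiv), NaOAc, AcOH, rt then 60–70 °C
Reagents that add atoms: bromine BrBr
Why: Electrophilic aromatic bromination; the methoxy group is the only strong donor, so the first bromine should enter para to it (C5 of ring B, giving 3) and the second ortho to it (C3 of ring B), the acetoxy group being too weak to direct to its own para position C4. NaOAc takes up HBr so that the ester and the methyl ether survive.

Step 3
Reactants: 4 2,3,5-tribromo-6-methoxyphenyl acetate
Product: 5 2,3,5-tribromo-6-methoxyphenol
Conditions: K2CO3 (1.5 equiv), MeOH, rt; aq. HCl work-up
Reagents that add atoms: none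
Why: Base-mediated methanolysis (transesterification) of an aryl acetate; the electron-poor aryloxide is a very good leaving group, and the aryl bromides and the methyl ether are inert.

Step 4
Reactants: 5 2,3,5-tribromo-6-methoxyphenol; 6 (Z)-1,2-dichloroethene (cis-1,2-dichloroethene, 5 equiv)
Product: 8 (Z)-2-chloroethenyl 2,3,5-tribromo-6-methoxyphenyl ether, via chloroethyne 7 (not isolated)
Conditions: KOH (powder, 4 equiv), DMSO, N2, rt to 50 °C
Reagents that add atoms: none
Why: Vinylic substitution by elimination–addition: KOH removes HCl from 6 by anti elimination to give 7 at low standing concentration, the phenoxide of 5 adds to its unsubstituted carbon, and the chlorovinyl anion is protonated trans to the entering oxygen, which sets the Z double bond. The excess of 6 should suppress a second addition.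

Step 5
Reactants: 8 (Z)-2-chloroethenyl 2,3,5-tribromo-6-methoxyphenyl ether
Product: 9 ethynyl 2,3,5-tribromo-6-methoxyphenyl ether (1,2,5-tribromo-3-(ethynyloxy)-4-methoxybenzene)
Conditions: KOtBu (1.3 equiv), THF, −40 to 0 °C; cold work-up, used at once
Reagents that add atoms: none
Why: Base-induced anti β-elimination (E2) of HCl from a (Z)-2-halovinyl ether, the classical entry to alkynyl ethers; in the Z isomer the hydrogen on the oxygen-bearing carbon is anti to chlorine. An alkoxide at low temperature, unlike an amide or organolithium base, should leave the aryl bromides alone.

Step 6
Reactants: 10 3-hydroxy-2H-pyran-2-one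
Product: 11 2-oxo-2H-pyran-3-yl acetate
Conditions: Ac2O, pyridine, CH2Cl2, 0 °C to rt
Reagents that add atoms: acetic anhydride CC(=O)OC(C)=O
Why: O-acetylation of the enolic hydroxyl; it removes the acidic proton that would add to the alkynyl ether and makes the pyrone a more electron-poor diene.

Step 7
Reactants: 9 ethynyl 2,3,5-tribromo-6-methoxyphenyl ether; 11 2-oxo-2H-pyran-3-yl acetate (3 equiv)
Product: 13 2-(2,3,5-tribromo-6-methoxyphenoxy)phenyl acetate, via bridged bicyclic lactone 12 (not isolated)
Conditions: PhMe, 120–130 °C, sealed tube, 9 added slowly to 11
Reagents that add atoms: none
Why: Thermal [4+2] cycloaddition of the pyrone diene (C3=C4–C5=C6 of 11) with the oxygen-substituted alkyne of 9 gives the 2-oxabicyclo[2.2.2]octadienone 12, which loses CO2 by retro-[4+2] and becomes the benzene ring. The closest known reaction type is the Diels–Alder/decarboxylation arene synthesis from 2-pyrones and electron-rich alkynes such as ynamines and alkoxyalkynes; this particular pair has not been tried. Ring A, a six-membered carbocycle, is closed by the intermolecular cycloaddition that forms C1'–C2' and C3'–C4' and is aromatised by the cycloreversion. No stereocentre persists: the two bridgehead centres of 12 form as a racemate and are erased when the bridge leaves. The step needs regioselectivity, since the other orientation would give the meta-dioxygenated isomer. This is secured by polarisation: the terminal alkyne carbon of 9 is its nucleophilic end and bonds to C6 of 11, the electrophilic diene terminus conjugated to the lactone carbonyl, so the aryloxy carbon bonds to the acetoxy-bearing C3. The aryl bromides, the methyl ether and the acetate are inert under neutral thermal conditions, and slow addition of 9 into an excess of 11 keeps the self-reaction of the alkynyl ether down.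

Step 8
Reactants: 13 2-(2,3,5-tribromo-6-methoxyphenoxy)phenyl acetate
Product: 14 2-(2,3,5-tribromo-6-methoxyphenoxy)phenol
Conditions: K2CO3 (1.5 equiv), MeOH, rt; aq. HCl work-up
Reagents that add atoms: none
Why: Base-mediated methanolysis of the aryl acetate frees the ring A hydroxyl; the diaryl ether, the methyl ether and the bromides are stable.

Step 9
Reactants: 14 2-(2,3,5-tribromo-6-methoxyphenoxy)phenol
Product: 15 4-bromo-2-(2,3,5-tribromo-6-methoxyphenoxy)phenol
Conditions: NBS (1.0 equiv), MeCN, −20 to 0 °C
Reagents that add atoms: N-bromosuccinimide O=C1CCC(=O)N1Br
Why: Electrophilic aromatic bromination; the free hydroxyl is the strongest donor in the molecule and directs para to C4', which a polar solvent and low temperature favour over ortho. Ring B is deactivated by three bromines and its single hydrogen lies between two of them.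

Step 10
Reactants: 15 4-bromo-2-(2,3,5-tribromo-6-methoxyphenoxy)phenol
Product: 17 3,4,6-tribromo-2-(5-bromo-2-hydroxyphenoxy)phenol, via bis(dibromoboryl) aryl borate 16 (not isolated)
Conditions: BBr3 (3 equiv), CH2Cl2, −78 to 0 °C; H2O work-up
Reagents that add atoms: none
Why: Lewis-acid cleavage of an aryl methyl ether: boron coordinates the ether oxygen and bromide attacks the methyl group (SN2), and the aryl borate 16 is hydrolysed on work-up. Diaryl ethers and aryl bromides do not react with BBr3 at this temperature.

## Compound list

1 | 2-bromo-6-methoxyphenol | COc1cccc(Br)c1O | starting material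
2 | 2-bromo-6-methoxyphenyl acetate | COc1cccc(Br)c1OC(C)=O | intermediate
3 | 2,3-dibromo-6-methoxyphenyl acetate | COc1ccc(Br)c(Br)c1OC(C)=O | intermediate (not isolated)
4 | 2,3,5-tribromo-6-methoxyphenyl acetate | COc1c(Br)cc(Br)c(Br)c1OC(C)=O | intermediate
5 | 2,3,5-tribromo-6-methoxyphenol | COc1c(Br)cc(Br)c(Br)c1O | intermediate
6 | (Z)-1,2-dichloroethene | Cl/C=C\Cl | starting material
7 | chloroethyne | ClC#C | intermediate (not isolated)
8 | (Z)-2-chloroethenyl 2,3,5-tribromo-6-methoxyphenyl ether (1,2,5-tribromo-3-{[(Z)-2-chloroethenyl]oxy}-4-methoxybenzene) | Cl/C=C\Oc1c(OC)c(Br)cc(Br)c1Br | intermediate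
9 | ethynyl 2,3,5-tribromo-6-methoxyphenyl ether (1,2,5-tribromo-3-(ethynyloxy)-4-methoxybenzene) | C#COc1c(OC)c(Br)cc(Br)c1Br | intermediate
10 | 3-hydroxy-2H-pyran-2-one | O=C1OC=CC=C1O | starting material
11 | 2-oxo-2H-pyran-3-yl acetate | CC(=O)OC1=CC=COC1=O | intermediate
12 | 3-oxo-5-(2,3,5-tribromo-6-methoxyphenoxy)-2-oxabicyclo[2.2.2]octa-5,7-dien-4-yl acetate (racemic, one enantiomer drawn) | CC(=O)O[C@]12C=C[C@H](C=C1Oc1c(OC)c(Br)cc(Br)c1Br)OC2=O | intermediate (not isolated)
13 | 2-(2,3,5-tribromo-6-methoxyphenoxy)phenyl acetate | CC(=O)Oc1ccccc1Oc1c(OC)c(Br)cc(Br)c1Br | intermediate
14 | 2-(2,3,5-tribromo-6-methoxyphenoxy)phenol | Oc1ccccc1Oc1c(OC)c(Br)cc(Br)c1Br | intermediate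
15 | 4-bromo-2-(2,3,5-tribromo-6-methoxyphenoxy)phenol | COc1c(Br)cc(Br)c(Br)c1Oc1cc(Br)ccc1O | intermediate
16 | dibromo{4-bromo-2-[2,3,5-tribromo-6-(dibromoboryloxy)phenoxy]phenoxy}borane | BrB(Br)Oc1ccc(Br)cc1Oc1c(OB(Br)Br)c(Br)cc(Br)c1Br | intermediate (not isolated)
17 | 3,4,6-tribromo-2-(5-bromo-2-hydroxyphenoxy)phenol | Oc1ccc(Br)cc1Oc1c(O)c(Br)cc(Br)c1Br | target

## Step count and uncertain steps

Total step count: 10. Longest linear sequence: 9 steps (steps 1–5 and 7–10); step 6 is a one-step side branch.

**Step 7 (key step).** The most likely failure is thermal self-reaction (oligomerisation) of the terminal aryl alkynyl ether before it is intercepted. Pyrone 11 is only a moderately electron-poor diene, and the alkyne of 9 is less electron-rich than an alkyl alkynyl ether because its oxygen is attached to an electron-poor ring. A second possibility is partial loss of regiocontrol, giving the meta isomer. The fallback drops the cycloaddition and builds the diaryl ether by nucleophilic aromatic substitution. It sets out from 5 and comes back at 15. Phenol 5 is heated with 4-bromo-2-fluoro-1-nitrobenzene and K2CO3 in DMF, where fluoride ortho to the nitro group is displaced, to give 4-bromo-1-nitro-2-(2,3,5-tribromo-6-methoxyphenoxy)benzene F1. Reduction with Fe powder and NH4Cl in aqueous ethanol, which spares aryl bromides, gives 4-bromo-2-(2,3,5-tribromo-6-methoxyphenoxy)aniline F2. Diazotisation with NaNO2 in aqueous H2SO4 gives the diazonium hydrogen sulfate F3, which is hydrolysed with Cu2O and Cu(NO3)2 in water to 15.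

**Step 5.** The base may remove the hydrogen on the chlorine-bearing carbon instead, which expels the stabilised phenoxide of 5 and reverses step 4. The alkoxide may also attack the freshly formed alkynyl ether. The fallback avoids alkoxide bases and halovinyl ethers. It sets out from 5 and comes back at 9. Phenol 5 is alkylated with 2-bromo-1,1-diethoxyethane (K2CO3, DMF, 120 °C) to 1,2,5-tribromo-3-(2,2-diethoxyethoxy)-4-methoxybenzene F4. Aqueous acid gives (2,3,5-tribromo-6-methoxyphenoxy)acetaldehyde F5. Treatment with nonafluorobutanesulfonyl fluoride and a phosphazene base in DMF converts F5 in one flask, through the enol nonaflate F6, into 9. The nonaflate is a far better leaving group than the aryloxide, so elimination should go only towards the alkyne.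

**Step 4.** The hindered, weakly nucleophilic phenoxide of 5 may add too slowly to chloroethyne, so that 7 oligomerises, or the product may eliminate and add a second phenoxide to give a bis(aryloxy)ethene. The fallback makes a halovinyl ether without any haloalkyne. It sets out from 5 and comes back at 9. Alkylation of 5 with excess 1,2-dibromoethane (K2CO3, acetone, reflux) gives 1,2,5-tribromo-3-(2-bromoethoxy)-4-methoxybenzene F7. KOtBu in THF eliminates HBr to the aryl vinyl ether F8. Br2 in CH2Cl2 at −78 °C adds across the vinyl group to give the 1,2-dibromoethyl ether F9. Et3N removes the labile α-bromide as HBr to give the 2-bromovinyl ether F10. F10 takes the place of 8 under the conditions of step 5 and gives 9.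

**Step 2.** The second bromination may stall at 3 because the ring is by then deactivated. Under forcing conditions HBr may instead cleave the acetate, after which bromination para to the freed hydroxyl (C4 of ring B) would follow. The fallback changes the mask to one that tolerates acid and Lewis acid and donates even less to C4. It sets out from 1 and comes back at 5. Compound 1 is converted with methanesulfonyl chloride and Et3N into 2-bromo-6-methoxyphenyl methanesulfonate F11. Bromination with Br2 and catalytic FeBr3 in CH2Cl2 gives 2,3,5-tribromo-6-methoxyphenyl methanesulfonate F12. Cleavage of the sulfonate with KOH in aqueous methanol at 65 °C gives 5.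

## Further compounds

F1 | step 7 | 4-bromo-1-nitro-2-(2,3,5-tribromo-6-methoxyphenoxy)benzene | COc1c(Br)cc(Br)c(Br)c1Oc1cc(Br)ccc1[N+](=O)[O-]
F2 | step 7 | 4-bromo-2-(2,3,5-tribromo-6-methoxyphenoxy)aniline | COc1c(Br)cc(Br)c(Br)c1Oc1cc(Br)ccc1N
F3 | step 7 | 4-bromo-2-(2,3,5-tribromo-6-methoxyphenoxy)benzenediazonium hydrogen sulfate | COc1c(Br)cc(Br)c(Br)c1Oc1cc(Br)ccc1[N+]#N.OS(=O)(=O)[O-]
F4 | step 5 | 1,2,5-tribromo-3-(2,2-diethoxyethoxy)-4-methoxybenzene | CCOC(COc1c(OC)c(Br)cc(Br)c1Br)OCC
F5 | step 5 | (2,3,5-tribromo-6-methoxyphenoxy)acetaldehyde | O=CCOc1c(OC)c(Br)cc(Br)c1Br
F6 | step 5 | (Z)-2-(2,3,5-tribromo-6-methoxyphenoxy)ethenyl nonafluorobutane-1-sulfonate | FC(F)(F)C(F)(F)C(F)(F)C(F)(F)S(=O)(=O)O/C=C\Oc1c(OC)c(Br)cc(Br)c1Br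
F7 | step 4 | 1,2,5-tribromo-3-(2-bromoethoxy)-4-methoxybenzene | BrCCOc1c(OC)c(Br)cc(Br)c1Br
F8 | step 4 | 1,2,5-tribromo-3-(ethenyloxy)-4-methoxybenzene | C=COc1c(OC)c(Br)cc(Br)c1Br
F9 | step 4 | 1,2,5-tribromo-3-(1,2-dibromoethoxy)-4-methoxybenzene (racemic) | BrCC(Br)Oc1c(OC)c(Br)cc(Br)c1Br
F10 | step 4 | 1,2,5-tribromo-3-{[(Z)-2-bromoethenyl]oxy}-4-methoxybenzene (E isomer may accompany it) | Br/C=C\Oc1c(OC)c(Br)cc(Br)c1Br
F11 | step 2 | 2-bromo-6-methoxyphenyl methanesulfonate | COc1cccc(Br)c1OS(C)(=O)=O
F12 | step 2 | 2,3,5-tribromo-6-methoxyphenyl methanesulfonate | COc1c(Br)cc(Br)c(Br)c1OS(C)(=O)=O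
A1 | alternative 1 | methyl 6-(5-bromo-2-methoxyphenoxy)-5-oxohexanoate | COC(=O)CCCC(=O)COc1cc(Br)ccc1OC
A2 | alternative 1 | 2-(5-bromo-2-methoxyphenoxy)cyclohexane-1,3-dione | COc1ccc(Br)cc1OC1C(=O)CCCC1=O
A3 | alternative 2 | 2-(2,3-didehydrophenyl)-4,4,5,5-tetramethyl-1,3,2-dioxaborolane (3-borylbenzyne) | CC1(C)OB(OC1(C)C)C1=CC=CC#C1
A4 | alternative 2 | 2-[3-bromo-2-(5-bromo-2-methoxyphenoxy)phenyl]-4,4,5,5-tetramethyl-1,3,2-dioxaborolane | COc1ccc(Br)cc1Oc1c(Br)cccc1B1OC(C)(C)C(C)(C)O1
A5 | alternative 3 | 1-(2,3,5-tribromo-6-methoxyphenoxy)propan-2-one | CC(=O)COc1c(OC)c(Br)cc(Br)c1Br
A6 | alternative 3 | N-[2-bromo-3-(dimethylamino)prop-2-en-1-ylidene]-N-methylmethanaminium hexafluorophosphate | CN(C)/C=C(Br)/C=[N+](C)C.F[P-](F)(F)(F)(F)F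
A7 | alternative 3 | 4-bromo-2-(2,3,5-tribromo-6-methoxyphenoxy)phenol | COc1c(Br)cc(Br)c(Br)c1Oc1cc(Br)ccc1O
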